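Sceptrin's cyclobutane is numbered as in the open-chain precursor: C2 (carboxyl-level, later CH2N), C3 (CH2O, later CH2N), C4 and C5 (imidazole-bearing). C2 sits between C3 and C5 and faces C4 across the ring, the 1,3-relationship left when the C2–C4 central bond of a bicyclo[1.1.0]butane-1-carboxylate is cleaved by a carbon nucleophile arriving at C4. In one flask a rhodium carbene at C2 of an (E)-2-diazo-5-imidazolylpent-4-enoate bearing the C3 stereocentre cyclopropanates C4=C5 (bonds C2–C5 and C2–C4), and an imidazolyl cuprate opens C2–C4 with inversion. The four-membered ring, the second imidazole and three stereocentres result.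

Key step: step 7

Remark on the structures: in the cyclobutane ester 17 the two imidazoles sit on adjacent ring carbons (C4 and C5). Counted from the ester carbon the ring is therefore 2-(silyloxymethyl)-3,4-bis(imidazolyl)-substituted, which is the pattern of sceptrin.

Remark on descriptors: C3 changes from R (9) to S (10, 11) only through CIP priorities; no bond to C3 is touched.

Remark on stoichiometry: steps 10, 12 and 14 act on both C2-related halves of the molecule and consume two equivalents of the atom-donating reagent. Both equivalents are written out on the lines that account for the atoms.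

Assumption: sceptrin leaves the last step as a salt and is converted to the neutral form by ion exchange.

Step 1
Reactants: 1 1H-imidazole-4-carbaldehyde; 2 dimethylsulfamoyl chloride
Product: 3 4-formyl-N,N-dimethylimidazole-1-sulfonamide
Conditions: Et3N, MeCN, rt → 50 °C
Reagents that add atoms: none
Why: N-sulfamoylation of the imidazole; sulfamoyl transfer is reversible under the conditions, so the less hindered 1,4-isomer should accumulate.

Step 2
Reactants: 3 4-formyl-N,N-dimethylimidazole-1-sulfonamide; 4 tert-butyldimethyl(prop-2-yn-1-yloxy)silane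
Product: 7 (1S,2E)-4-(tert-butyldimethylsilyloxy)-1-[1-(dimethylsulfamoyl)imidazol-4-yl]but-2-en-1-ol, via alkenyldicyclohexylborane 5 (not isolated), via alkenyl(methyl)zinc 6 (not isolated)
Conditions: Cy2BH (from BH3·SMe2, cyclohexene), toluene, 0 °C → rt; Me2Zn, −78 °C; (2S)-(−)-3-exo-morpholinoisoborneol (5 mol%), then 3, −20 → 0 °C; aq. NH4Cl
Reagents that add atoms: none
Why: Syn hydroboration gives the (E)-alkenylborane, boron–zinc exchange gives the alkenylzinc, and the chiral zinc aminoalkoxide delivers the alkenyl group to the Si face of the aldehyde (ligand-accelerated organozinc addition), which sets the (S)-carbinol.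

Step 3
Reactants: 7 (1S,2E)-4-(tert-butyldimethylsilyloxy)-1-[1-(dimethylsulfamoyl)imidazol-4-yl]but-2-en-1-ol
Product: 9 ethyl (3R,4E)-3-[(tert-butyldimethylsilyloxy)methyl]-5-[1-(dimethylsulfamoyl)imidazol-4-yl]pent-4-enoate, via mixed ketene acetal 8 (not isolated)
Conditions: MeC(OEt)3, EtCO2H (cat.), xylene, 135 °C, removal of EtOH
Reagents that add atoms: triethyl orthoacetate, CC(OCC)(OCC)OCC
Why: Johnson–Claisen rearrangement through a chair transition state with the imidazolyl group equatorial transfers the carbinol chirality suprafacially to C3 (R) and forms the E-alkene.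

Step 4
Reactants: 9 ethyl (3R,4E)-3-[(tert-butyldimethylsilyloxy)methyl]-5-[1-(dimethylsulfamoyl)imidazol-4-yl]pent-4-enoate
Product: 11 ethyl (3S,4E)-3-[(tert-butyldimethylsilyloxy)methyl]-2-diazo-5-[1-(dimethylsulfamoyl)imidazol-4-yl]pent-4-enoate, via 2-trifluoroacetyl ester 10 (not isolated)
Conditions: LiN(SiMe3)2, THF, −78 °C; CF3CO2CH2CF3; aq. NH4Cl; then 4-acetamidobenzenesulfonyl azide (p-ABSA), Et3N, MeCN, rt
Reagents that add atoms: 4-acetamidobenzenesulfonyl azide, CC(=O)Nc1ccc(cc1)S(=O)(=O)N=[N+]=[N-]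
Why: Deacylative Regitz diazo transfer: C-trifluoroacetylation of the ester enolate activates C2, and attack on the sulfonyl azide followed by transfer of the trifluoroacetyl group to the sulfonamide nitrogen should give the diazo ester without touching C3.

Step 5
Reactants: 12 4-iodo-1H-imidazole; 2 dimethylsulfamoyl chloride
Product: 13 4-iodo-N,N-dimethylimidazole-1-sulfonamide
Conditions: Et3N, CH2Cl2, rt
Reagents that add atoms: none
Why: N-sulfamoylation; the 1,4-isomer, which has the sulfamoyl group remote from iodine, is the thermodynamic product.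

Step 6
Reactants: 13 4-iodo-N,N-dimethylimidazole-1-sulfonamide
Product: 14 [1-(dimethylsulfamoyl)imidazol-4-yl]magnesium chloride
Conditions: i-PrMgCl·LiCl, THF, −20 → 0 °C; the THF solution is used directly in step 7
Reagents that add atoms: isopropylmagnesium chloride–lithium chloride, CC(C)[Mg]Cl.[Li+].[Cl-]
Why: Iodine–magnesium exchange is driven by formation of the more stable sp2 heteroaryl Grignard reagent; at or below 0 °C it should neither isomerise nor attack the sulfamoyl group.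

Step 7
Reactants: 11 ethyl (3S,4E)-3-[(tert-butyldimethylsilyloxy)methyl]-2-diazo-5-[1-(dimethylsulfamoyl)imidazol-4-yl]pent-4-enoate; 14 [1-(dimethylsulfamoyl)imidazol-4-yl]magnesium chloride
Product: 17 ethyl (1S,2S,3R,4R)-2-[(tert-butyldimethylsilyloxy)methyl]-3,4-bis[1-(dimethylsulfamoyl)imidazol-4-yl]cyclobutane-1-carboxylate (all-trans), via exo-exo bicyclobutane ester 15 (not isolated), via chloromagnesium enolate 16 (not isolated)
Conditions: 11 added slowly to Rh2(O2CCPh3)4 (1 mol%), toluene, −78 °C; then CuBr·SMe2 (0.3 equiv), PBu3, 14 (2 equiv, THF), −78 → 0 °C; then EtOH, NaOEt (0.5 equiv), 0 °C → rt; aq. NH4Cl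
Reagents that add atoms: none
Why: Rh2(O2CCPh3)4 converts 11 into a dirhodium carbene at C2 that adds across the tethered C4=C5 bond in a [2+1] sense, forming C2–C5 and the strained central bond C2–C4 of bicyclobutane 15; the imidazolylcopper species formed from 14 and CuBr·SMe2 then attacks the unsubstituted bridgehead C4 from the side opposite the central bond, cleaving C2–C4 and leaving ester enolate 16, which ethanol protonates. The closest known reaction type is the dirhodium-catalysed intramolecular bicyclobutanation of (E)-2-diazo-5-arylpent-4-enoates followed in the same flask by copper-mediated homoconjugate Grignard addition. The four-membered ring is closed by the carbene cycloaddition (C2 bridging C4 and C5) and survives as the perimeter of the bicyclobutane when the central bond is opened in a strain-release SN2-like step. C5 is set by stereospecific syn addition to the E-alkene (imidazole exo) on the face dictated by C3, whose CH2OTBS group goes exo rather than into the fold of the bicycle; C4 is set by inversion at the bridgehead, which places the new imidazole trans to both exo groups; C2 is set by reversible enolisation with ethoxide, which leaves the ester trans to both neighbours. The step needs cyclopropanation to outrun 1,2-hydride shift from the tertiary allylic C3–H, which the bulky triphenylacetate ligands (holding the small C3–H in the carbene plane, orthogonal to the vacant orbital) and −78 °C should favour, and it needs the sulfamoyl groups to keep the imidazole N3 atoms from binding rhodium.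

Step 8
Reactants: 17 ethyl (1S,2S,3R,4R)-2-[(tert-butyldimethylsilyloxy)methyl]-3,4-bis[1-(dimethylsulfamoyl)imidazol-4-yl]cyclobutane-1-carboxylate
Product: 18 [(1S,2S,3R,4R)-2-[(tert-butyldimethylsilyloxy)methyl]-3,4-bis[1-(dimethylsulfamoyl)imidazol-4-yl]cyclobutyl]methanol
Conditions: i-Bu2AlH, CH2Cl2, −78 → 0 °C; aq. KNaC4H4O6
Reagents that add atoms: none
Why: Hydride reduction of the ester to the primary alcohol; sulfamoyl groups and the silyl ether are inert to i-Bu2AlH at low temperature, and C2 is no longer epimerisable afterwards.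

Step 9
Reactants: 18 [(1S,2S,3R,4R)-2-[(tert-butyldimethylsilyloxy)methyl]-3,4-bis[1-(dimethylsulfamoyl)imidazol-4-yl]cyclobutyl]methanol
Product: 19 (1S,2S,3R,4R)-1,2-bis[(tert-butyldimethylsilyloxy)methyl]-3,4-bis[1-(dimethylsulfamoyl)imidazol-4-yl]cyclobutane
Conditions: TBSCl, imidazole, DMF, rt
Reagents that add atoms: tert-butyldimethylsilyl chloride, CC(C)(C)[Si](C)(C)Cl
Why: Standard silylation of a primary alcohol removes the only acidic proton before the organolithium step and makes the molecule C2-symmetric.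

Step 10
Reactants: 19 (1S,2S,3R,4R)-1,2-bis[(tert-butyldimethylsilyloxy)methyl]-3,4-bis[1-(dimethylsulfamoyl)imidazol-4-yl]cyclobutane
Product: 20 (1S,2S,3R,4R)-1,2-bis[(tert-butyldimethylsilyloxy)methyl]-3,4-bis[2-azido-1-(dimethylsulfamoyl)imidazol-4-yl]cyclobutane
Conditions: n-BuLi (2.4 equiv), THF, −78 °C; TsN3 (2.6 equiv), −78 °C → rt; aq. NH4Cl
Reagents that add atoms: 4-methylbenzenesulfonyl azide (two equivalents), Cc1ccc(cc1)S(=O)(=O)N=[N+]=[N-].Cc1ccc(cc1)S(=O)(=O)N=[N+]=[N-]
Why: Directed lithiation takes place at each imidazole C2–H, the most acidic site between the two ring nitrogens and next to the sulfamoyl group, and each heteroaryllithium attacks the terminal nitrogen of one sulfonyl azide, the triazenyl anion collapsing to aryl azide and sulfinate (electrophilic azide transfer).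

Step 11
Reactants: 20 (1S,2S,3R,4R)-1,2-bis[(tert-butyldimethylsilyloxy)methyl]-3,4-bis[2-azido-1-(dimethylsulfamoyl)imidazol-4-yl]cyclobutane
Product: 21 [(1S,2S,3R,4R)-3,4-bis[2-azido-1-(dimethylsulfamoyl)imidazol-4-yl]cyclobutane-1,2-diyl]dimethanol
Conditions: camphorsulfonic acid (cat.), MeOH/CH2Cl2, rt
Reagents that add atoms: none
Why: Acid-catalysed methanolysis cleaves primary silyl ethers, while azides and sulfamoyl groups tolerate catalytic acid at room temperature.

Step 12
Reactants: 21 [(1S,2S,3R,4R)-3,4-bis[2-azido-1-(dimethylsulfamoyl)imidazol-4-yl]cyclobutane-1,2-diyl]dimethanol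
Product: 23 (1R,2R,3S,4S)-1,2-bis(azidomethyl)-3,4-bis[2-azido-1-(dimethylsulfamoyl)imidazol-4-yl]cyclobutane (kept in solution), via bis-mesylate 22 (not isolated)
Conditions: MsCl (2.5 equiv), Et3N, CH2Cl2, 0 °C; then NaN3 (3 equiv), DMF, 60 °C
Reagents that add atoms: sodium azide (two equivalents), [Na+].[N-]=[N+]=[N-].[Na+].[N-]=[N+]=[N-]
Why: Mesylation followed by SN2 displacement with azide at both primary cyclobutylmethyl carbons cannot epimerise the ring (the descriptors change only through CIP priorities).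

Step 13
Reactants: 23 (1R,2R,3S,4S)-1,2-bis(azidomethyl)-3,4-bis[2-azido-1-(dimethylsulfamoyl)imidazol-4-yl]cyclobutane
Product: 24 (1R,2R,3S,4S)-1,2-bis(aminomethyl)-3,4-bis[2-amino-1-(dimethylsulfamoyl)imidazol-4-yl]cyclobutane
Conditions: H2 (1 atm), Pd/C, MeOH, rt
Reagents that add atoms: none
Why: Catalytic hydrogenation reduces alkyl and heteroaryl azides alike to amines with loss of N2 and leaves N–S bonds and the ring untouched.

Step 14
Reactants: 24 (1R,2R,3S,4S)-1,2-bis(aminomethyl)-3,4-bis[2-amino-1-(dimethylsulfamoyl)imidazol-4-yl]cyclobutane; 25 1-(4-bromo-1H-pyrrol-2-yl)-2,2,2-trichloroethanone (two equivalents)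
Product: 26 N,N'-{[(1R,2R,3S,4S)-3,4-bis[2-amino-1-(dimethylsulfamoyl)imidazol-4-yl]cyclobutane-1,2-diyl]bis(methylene)}bis(4-bromo-1H-pyrrole-2-carboxamide)
Conditions: 25 (2.1 equiv), i-Pr2NEt, DMF, rt
Reagents that add atoms: 1-(4-bromo-1H-pyrrol-2-yl)-2,2,2-trichloroethanone (second equivalent of 25), O=C(c1cc(Br)c[nH]1)C(Cl)(Cl)Cl
Why: Haloform-type acyl transfer from one trichloromethyl ketone to each of the two aliphatic amines, with loss of two molecules of chloroform, should leave the sulfamoylated 2-aminoimidazole nitrogens alone because they are amidine-like and poorly nucleophilic.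

Step 15
Reactants: 26 N,N'-{[(1R,2R,3S,4S)-3,4-bis[2-amino-1-(dimethylsulfamoyl)imidazol-4-yl]cyclobutane-1,2-diyl]bis(methylene)}bis(4-bromo-1H-pyrrole-2-carboxamide)
Product: 27 sceptrin
Conditions: 3 M aq. HCl/dioxane, 70 °C; then basic ion-exchange resin
Reagents that add atoms: none
Why: Acid hydrolysis of the two N-sulfamoyl groups, activated by protonation of the aminoimidazole, should be much faster than hydrolysis of the pyrrole carboxamides and touches no stereocentre.

Compound list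

1 | 1H-imidazole-4-carbaldehyde | O=Cc1c[nH]cn1 | starting material
2 | dimethylsulfamoyl chloride | CN(C)S(=O)(=O)Cl | starting material
3 | 4-formyl-N,N-dimethylimidazole-1-sulfonamide | O=Cc1cn(S(=O)(=O)N(C)C)cn1 | intermediate
4 | tert-butyldimethyl(prop-2-yn-1-yloxy)silane | C#CCO[Si](C)(C)C(C)(C)C | starting material
5 | [(E)-3-(tert-butyldimethylsilyloxy)prop-1-enyl]dicyclohexylborane | C1CCCCC1B(/C=C/CO[Si](C)(C)C(C)(C)C)C1CCCCC1 | intermediate
6 | [(E)-3-(tert-butyldimethylsilyloxy)prop-1-enyl](methyl)zinc | C[Zn]/C=C/CO[Si](C)(C)C(C)(C)C | intermediate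
7 | (1S,2E)-4-(tert-butyldimethylsilyloxy)-1-[1-(dimethylsulfamoyl)imidazol-4-yl]but-2-en-1-ol | O[C@H](c1cn(S(=O)(=O)N(C)C)cn1)/C=C/CO[Si](C)(C)C(C)(C)C | intermediate
8 | 1-ethoxyvinyl ether of 7 (mixed ketene acetal, carbinol centre unchanged) | C=C(OCC)O[C@H](c1cn(S(=O)(=O)N(C)C)cn1)/C=C/CO[Si](C)(C)C(C)(C)C | intermediate
9 | ethyl (3R,4E)-3-[(tert-butyldimethylsilyloxy)methyl]-5-[1-(dimethylsulfamoyl)imidazol-4-yl]pent-4-enoate | CCOC(=O)C[C@@H](CO[Si](C)(C)C(C)(C)C)/C=C/c1cn(S(=O)(=O)N(C)C)cn1 | intermediate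
10 | ethyl (3S,4E)-3-[(tert-butyldimethylsilyloxy)methyl]-5-[1-(dimethylsulfamoyl)imidazol-4-yl]-2-(trifluoroacetyl)pent-4-enoate (C2 undefined) | CCOC(=O)C(C(=O)C(F)(F)F)[C@@H](CO[Si](C)(C)C(C)(C)C)/C=C/c1cn(S(=O)(=O)N(C)C)cn1 | intermediate
11 | ethyl (3S,4E)-3-[(tert-butyldimethylsilyloxy)methyl]-2-diazo-5-[1-(dimethylsulfamoyl)imidazol-4-yl]pent-4-enoate | CCOC(=O)C(=[N+]=[N-])[C@@H](CO[Si](C)(C)C(C)(C)C)/C=C/c1cn(S(=O)(=O)N(C)C)cn1 | intermediate
12 | 4-iodo-1H-imidazole | Ic1c[nH]cn1 | starting material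
13 | 4-iodo-N,N-dimethylimidazole-1-sulfonamide | Ic1cn(S(=O)(=O)N(C)C)cn1 | intermediate
14 | [1-(dimethylsulfamoyl)imidazol-4-yl]magnesium chloride | Cl[Mg]c1cn(S(=O)(=O)N(C)C)cn1 | intermediate
15 | ethyl exo,exo-2-[(tert-butyldimethylsilyloxy)methyl]-4-[1-(dimethylsulfamoyl)imidazol-4-yl]bicyclo[1.1.0]butane-1-carboxylate | CCOC(=O)[C@@]12[C@@H](CO[Si](C)(C)C(C)(C)C)[C@@H]1[C@H]2c1cn(S(=O)(=O)N(C)C)cn1 | intermediate
16 | chloromagnesium enolate of 17 (C2 trigonal; imidazoles at C4 and C5 trans to each other, CH2OTBS at C3 trans to the C4 imidazole) | CCOC(O[Mg]Cl)=C1[C@@H](CO[Si](C)(C)C(C)(C)C)[C@H](c2cn(S(=O)(=O)N(C)C)cn2)[C@H]1c1cn(S(=O)(=O)N(C)C)cn1 | intermediate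
17 | ethyl (1S,2S,3R,4R)-2-[(tert-butyldimethylsilyloxy)methyl]-3,4-bis[1-(dimethylsulfamoyl)imidazol-4-yl]cyclobutane-1-carboxylate (all-trans) | CCOC(=O)[C@@H]1[C@@H](CO[Si](C)(C)C(C)(C)C)[C@H](c2cn(S(=O)(=O)N(C)C)cn2)[C@H]1c1cn(S(=O)(=O)N(C)C)cn1 | intermediate
18 | [(1S,2S,3R,4R)-2-[(tert-butyldimethylsilyloxy)methyl]-3,4-bis[1-(dimethylsulfamoyl)imidazol-4-yl]cyclobutyl]methanol | OC[C@@H]1[C@@H](CO[Si](C)(C)C(C)(C)C)[C@H](c2cn(S(=O)(=O)N(C)C)cn2)[C@H]1c1cn(S(=O)(=O)N(C)C)cn1 | intermediate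
19 | (1S,2S,3R,4R)-1,2-bis[(tert-butyldimethylsilyloxy)methyl]-3,4-bis[1-(dimethylsulfamoyl)imidazol-4-yl]cyclobutane (all-trans) | CC(C)(C)[Si](C)(C)OC[C@@H]1[C@@H](CO[Si](C)(C)C(C)(C)C)[C@H](c2cn(S(=O)(=O)N(C)C)cn2)[C@H]1c1cn(S(=O)(=O)N(C)C)cn1 | intermediate
20 | (1S,2S,3R,4R)-1,2-bis[(tert-butyldimethylsilyloxy)methyl]-3,4-bis[2-azido-1-(dimethylsulfamoyl)imidazol-4-yl]cyclobutane | CC(C)(C)[Si](C)(C)OC[C@@H]1[C@@H](CO[Si](C)(C)C(C)(C)C)[C@H](c2cn(S(=O)(=O)N(C)C)c(N=[N+]=[N-])n2)[C@H]1c1cn(S(=O)(=O)N(C)C)c(N=[N+]=[N-])n1 | intermediate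
21 | [(1S,2S,3R,4R)-3,4-bis[2-azido-1-(dimethylsulfamoyl)imidazol-4-yl]cyclobutane-1,2-diyl]dimethanol | OC[C@@H]1[C@@H](CO)[C@H](c2cn(S(=O)(=O)N(C)C)c(N=[N+]=[N-])n2)[C@H]1c1cn(S(=O)(=O)N(C)C)c(N=[N+]=[N-])n1 | intermediate
22 | bis(methanesulfonate) of diol 21 | CS(=O)(=O)OC[C@@H]1[C@@H](COS(C)(=O)=O)[C@H](c2cn(S(=O)(=O)N(C)C)c(N=[N+]=[N-])n2)[C@H]1c1cn(S(=O)(=O)N(C)C)c(N=[N+]=[N-])n1 | intermediate
23 | (1R,2R,3S,4S)-1,2-bis(azidomethyl)-3,4-bis[2-azido-1-(dimethylsulfamoyl)imidazol-4-yl]cyclobutane | [N-]=[N+]=NC[C@@H]1[C@@H](CN=[N+]=[N-])[C@H](c2cn(S(=O)(=O)N(C)C)c(N=[N+]=[N-])n2)[C@H]1c1cn(S(=O)(=O)N(C)C)c(N=[N+]=[N-])n1 | intermediate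
24 | (1R,2R,3S,4S)-1,2-bis(aminomethyl)-3,4-bis[2-amino-1-(dimethylsulfamoyl)imidazol-4-yl]cyclobutane | NC[C@@H]1[C@@H](CN)[C@H](c2cn(S(=O)(=O)N(C)C)c(N)n2)[C@H]1c1cn(S(=O)(=O)N(C)C)c(N)n1 | intermediate
25 | 1-(4-bromo-1H-pyrrol-2-yl)-2,2,2-trichloroethanone | O=C(c1cc(Br)c[nH]1)C(Cl)(Cl)Cl | starting material
26 | N,N'-{[(1R,2R,3S,4S)-3,4-bis[2-amino-1-(dimethylsulfamoyl)imidazol-4-yl]cyclobutane-1,2-diyl]bis(methylene)}bis(4-bromo-1H-pyrrole-2-carboxamide) | O=C(NC[C@@H]1[C@@H](CNC(=O)c2cc(Br)c[nH]2)[C@H](c2cn(S(=O)(=O)N(C)C)c(N)n2)[C@H]1c1cn(S(=O)(=O)N(C)C)c(N)n1)c1cc(Br)c[nH]1 | intermediate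
27 | sceptrin (all-trans; imidazole-bearing ring carbons S,S and amidomethyl-bearing ring carbons R,R) | Nc1ncc([C@H]2[C@H](CNC(=O)c3cc(Br)c[nH]3)[C@@H](CNC(=O)c3cc(Br)c[nH]3)[C@@H]2c2cnc(N)[nH]2)[nH]1 | target

Total step count: 15. Longest linear sequence: 13 steps (steps 1–4 and 7–15).

Steps most likely to fail

1. Step 7. Hydride migration from C3 to the carbene carbon may outrun cyclopropanation, the imidazole nitrogens may bind the catalyst, or the carbene may add to the wrong alkene face. Fallback, setting out from 4 and 13 and returning at 19: the ring is assembled by head-to-head [2+2] dimerisation instead of carbene chemistry. Hydroboration of 4 with pinacolborane (Cy2BH cat., rt) should give (E)-alkenylboronate F1. Suzuki–Miyaura coupling of F1 with iodide 13 (Pd(PPh3)4, K3PO4, dioxane/H2O, 80 °C) should give the (E)-allyl silyl ether F2. Visible-light triplet sensitisation of F2 (Ir[dF(CF3)ppy]2(dtbbpy)PF6, MeCN, blue LEDs) should dimerise it to the all-trans cyclobutane as a racemate. Preparative chromatography on a chiral stationary phase would then separate 19 from the enantiomer of 19 F3, and the route continues at step 10.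

2. Step 2. Chelation of zinc between N3 and the formyl oxygen may accelerate uncatalysed addition and erode enantioselectivity. Fallback, setting out from 3 and 4 and returning at 7: the carbinol is set by ketone reduction. The lithium acetylide of 4 (n-BuLi, THF, −78 °C) adds to 3 to give the racemic propargylic alcohol F4. Oxidation with MnO2 (CH2Cl2, rt) gives ynone F5. Reduction with (R)-Alpine-Borane, in which the alkynyl group acts as the small substituent, should give the (S)-propargylic alcohol F6. Trans-hydroalumination with NaAlH2(OCH2CH2OMe)2 (THF, 0 °C) returns to 7.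

3. Step 4. C-Trifluoroacetylation of the ester enolate may be incomplete or reversible, so that diazo transfer does not take place. Fallback, setting out from 7 and returning at 11: the activating acyl group is carried through the sigmatropic step. Acetoacetylation of 7 (2,2,6-trimethyl-1,3-dioxin-4-one, xylene, 120 °C) gives the allylic acetoacetate F7. Its dianion (LiN(i-Pr)2, 2.2 equiv, THF, −78 °C → rt) should undergo Carroll rearrangement through the same chair, without decarboxylation, to the β-keto acid F8. O-Ethylation (Et3OBF4, i-Pr2NEt, CH2Cl2, 0 °C) gives the ethyl 2-acetyl ester F9. Deacetylative diazo transfer (p-ABSA, DBU, MeCN, 0 °C) returns to 11.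

Further compounds

F1 | step 7 | 2-[(E)-3-(tert-butyldimethylsilyloxy)prop-1-enyl]-4,4,5,5-tetramethyl-1,3,2-dioxaborolane | CC1(C)OB(/C=C/CO[Si](C)(C)C(C)(C)C)OC1(C)C
F2 | step 7 | 4-[(E)-3-(tert-butyldimethylsilyloxy)prop-1-enyl]-N,N-dimethylimidazole-1-sulfonamide | CC(C)(C)[Si](C)(C)OC/C=C/c1cn(S(=O)(=O)N(C)C)cn1
F3 | step 7 | (1R,2R,3S,4S)-1,2-bis[(tert-butyldimethylsilyloxy)methyl]-3,4-bis[1-(dimethylsulfamoyl)imidazol-4-yl]cyclobutane (enantiomer of 19) | CC(C)(C)[Si](C)(C)OC[C@H]1[C@H](CO[Si](C)(C)C(C)(C)C)[C@@H](c2cn(S(=O)(=O)N(C)C)cn2)[C@@H]1c1cn(S(=O)(=O)N(C)C)cn1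
F4 | step 2 | racemic 4-(tert-butyldimethylsilyloxy)-1-[1-(dimethylsulfamoyl)imidazol-4-yl]but-2-yn-1-ol | OC(C#CCO[Si](C)(C)C(C)(C)C)c1cn(S(=O)(=O)N(C)C)cn1
F5 | step 2 | 4-(tert-butyldimethylsilyloxy)-1-[1-(dimethylsulfamoyl)imidazol-4-yl]but-2-yn-1-one | O=C(C#CCO[Si](C)(C)C(C)(C)C)c1cn(S(=O)(=O)N(C)C)cn1
F6 | step 2 | (1S)-4-(tert-butyldimethylsilyloxy)-1-[1-(dimethylsulfamoyl)imidazol-4-yl]but-2-yn-1-ol | O[C@H](c1cn(S(=O)(=O)N(C)C)cn1)C#CCO[Si](C)(C)C(C)(C)C
F7 | step 4 | (1S,2E)-4-(tert-butyldimethylsilyloxy)-1-[1-(dimethylsulfamoyl)imidazol-4-yl]but-2-enyl 3-oxobutanoate | CC(=O)CC(=O)O[C@H](c1cn(S(=O)(=O)N(C)C)cn1)/C=C/CO[Si](C)(C)C(C)(C)C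
F8 | step 4 | (3S,4E)-2-acetyl-3-[(tert-butyldimethylsilyloxy)methyl]-5-[1-(dimethylsulfamoyl)imidazol-4-yl]pent-4-enoic acid (C2 undefined) | CC(=O)C(C(=O)O)[C@@H](CO[Si](C)(C)C(C)(C)C)/C=C/c1cn(S(=O)(=O)N(C)C)cn1
F9 | step 4 | ethyl (3S,4E)-2-acetyl-3-[(tert-butyldimethylsilyloxy)methyl]-5-[1-(dimethylsulfamoyl)imidazol-4-yl]pent-4-enoate (C2 undefined) | CCOC(=O)C(C(C)=O)[C@@H](CO[Si](C)(C)C(C)(C)C)/C=C/c1cn(S(=O)(=O)N(C)C)cn1
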